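The route rests on cutting the seven-membered ring of the hydroazulene at two bonds, C3a–C4 and C6–C7. Because C4 carries the gem-dimethyl group beside one ring-fusion carbon and C8, the later C=CH2 carbon, lies beside the other, the ring divides into a cyclopentenyl 2-ethoxydiene (C3a, C8a, C8, C7) and a Me2C=CH–CH carbene (C4, C5, C6). Zinc-mediated cyclopropanation followed by divinylcyclopropane rearrangement closes the ring, sets the C3a stereocentre and leaves C8 as a masked ketone in one operation. The precursor is an enantiopure cyclopentene whose quaternary carbon holds a methyl group and a dioxolane, next to a 1-ethoxyvinyl group.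

Key step: step 9

Remarks on the chemistry (one line each):
- Labels: hydroazulene atoms follow azulene numbering (C1 quaternary, C3a/C8a ring fusion, C4 = CMe2, C8 = methylidene carbon); lactone-acetal atoms follow 2,7-dioxabicyclo[3.2.1]octane numbering with primes (C1′ acetal, C3′ carbonyl, C4′, C5′, C6′ ester-bearing, C8′ bearing the hydroazulenyl group), also in the monocyclic precursors; Az = (1R,3aR,8aS)-1,4,4-trimethyl-8-methylidenedecahydroazulen-1-yl.
- The allylic alcohol partner must supply five carbons (C6′, C5′, C4′, C3′ and the ester carbon), so the four-carbon hydroxy ester is first extended by cross-metathesis with an acrylate.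
- A radical that carries the bulky hydroazulenyl group is expected to close trans to the new side chain, which is the wrong C8′ configuration, so C8′ is reset in steps 18–20 by hydrogen-atom transfer.
- Assumption: the cinchoninium salt of step 1 gives the (R)-ester; if not, its pseudoenantiomer N-(9-anthracenylmethyl)cinchonidinium chloride is used.

Step 1
Reactants: 1 tert-butyl 2-oxocyclopentane-1-carboxylate
Product: 2 tert-butyl (R)-1-methyl-2-oxocyclopentane-1-carboxylate
Conditions: MeI, N-(9-anthracenylmethyl)cinchoninium chloride (10 mol%), 50% aqueous KOH, toluene, 0 °C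
Reagents that add atoms: iodomethane CI
Why: Asymmetric phase-transfer alkylation, in which the β-keto ester enolate is methylated inside a tight ion pair with the chiral ammonium cation, so that one enolate face is exposed and the quaternary carbon (later C1) should form as R, the tert-butyl ester supplying the bulk on which face selection depends.

Step 2
Reactants: 2 tert-butyl (R)-1-methyl-2-oxocyclopentane-1-carboxylate
Product: 3 tert-butyl (R)-1-methyl-2-(trifluoromethylsulfonyloxy)cyclopent-2-ene-1-carboxylate
Conditions: KN(SiMe3)2, THF, −78 °C; PhNTf2, −78 → 0 °C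
Reagents that add atoms: N-phenylbis(trifluoromethanesulfonimide) O=S(=O)(N(c1ccccc1)S(=O)(=O)C(F)(F)F)C(F)(F)F
Why: Enolate O-triflation, regiospecific because the ketone has α-hydrogens on one side only, and without effect on the quaternary stereocentre.

Step 3
Reactants: 3 tert-butyl (R)-1-methyl-2-(trifluoromethylsulfonyloxy)cyclopent-2-ene-1-carboxylate
Product: 4 [(S)-1-methyl-2-(trifluoromethylsulfonyloxy)cyclopent-2-en-1-yl]methanol
Conditions: iBu2AlH (3 equiv), CH2Cl2, −78 → 0 °C; aqueous potassium sodium tartrate
Reagents that add atoms: none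
Why: Hydride reduction of the ester to the primary alcohol, which the vinyl triflate tolerates; the descriptor changes only through the priority rules.

Step 4
Reactants: 4 [(S)-1-methyl-2-(trifluoromethylsulfonyloxy)cyclopent-2-en-1-yl]methanol
Product: 5 (R)-1-methyl-2-(trifluoromethylsulfonyloxy)cyclopent-2-ene-1-carbaldehyde
Conditions: Dess–Martin periodinane, CH2Cl2, room temperature
Reagents that add atoms: none
Why: Dess–Martin oxidation stops at the aldehyde under neutral conditions, and the aldehyde has no α-hydrogen and cannot epimerise.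

Step 5
Reactants: 5 (R)-1-methyl-2-(trifluoromethylsulfonyloxy)cyclopent-2-ene-1-carbaldehyde
Product: 6 (R)-5-(1,3-dioxolan-2-yl)-5-methylcyclopent-1-en-1-yl trifluoromethanesulfonate
Conditions: ethylene glycol, TsOH·H2O (5 mol%), benzene, reflux, Dean–Stark trap
Reagents that add atoms: ethane-1,2-diol OCCO
Why: Acid-catalysed acetalisation with azeotropic removal of water, which the acid-stable vinyl triflate survives, installs a branched, carbene-inert group that is clearly larger than the methyl group on the same carbon.

Step 6
Reactants: 6 (R)-5-(1,3-dioxolan-2-yl)-5-methylcyclopent-1-en-1-yl trifluoromethanesulfonate; 7 tributyl(1-ethoxyvinyl)stannane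
Product: 8 2-[(R)-2-(1-ethoxyvinyl)-1-methylcyclopent-2-en-1-yl]-1,3-dioxolane
Conditions: Pd(PPh3)4 (5 mol%), LiCl (3 equiv), THF, 65 °C; base-washed silica
Reagents that add atoms: none
Why: Stille coupling (oxidative addition of zerovalent palladium to the vinyl triflate, chloride-assisted transmetalation of the α-alkoxyvinyl group, reductive elimination) gives the 2-ethoxy-1,3-diene without touching the acetal or the stereocentre.

Step 7
Reactants: 9 3-methylbut-2-enal
Product: 10 3-methylbut-2-enal tosylhydrazone
Conditions: TsNHNH2, MeOH, room temperature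
Reagents that add atoms: 4-methylbenzenesulfonohydrazide Cc1ccc(cc1)S(=O)(=O)NN
Why: Condensation of the aldehyde with the sulfonyl hydrazide gives the crystalline hydrazone.

Step 8
Reactants: 10 3-methylbut-2-enal tosylhydrazone
Product: 13 3,3-dimethylcyclopropene, via sodium tosylhydrazonate 11 (not isolated), via diazoalkene 12 (not isolated)
Conditions: NaOMe (1.05 equiv), MeOH, then evaporation; diglyme, 150 °C, N2 sweep, trap at −78 °C
Reagents that add atoms: none
Why: Bamford–Stevens reaction, in which the salt expels sulfinate to the vinyldiazoalkane, which loses N2 to a vinylcarbene that closes to the cyclopropene, and this is swept out of the hot zone as it forms.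

Step 9
Reactants: 8 2-[(R)-2-(1-ethoxyvinyl)-1-methylcyclopent-2-en-1-yl]-1,3-dioxolane; 13 3,3-dimethylcyclopropene
Product: 15 2-[(1R,3aS)-8-ethoxy-1,4,4-trimethyl-1,2,3,3a,4,7-hexahydroazulen-1-yl]-1,3-dioxolane, via cis-divinylcyclopropane 14 (not isolated)
Conditions: ZnCl2 (10 mol%), CH2Cl2, 0 °C → room temperature; filtration through basic Al2O3; toluene, 110 °C
Reagents that add atoms: none
Why: ZnCl2 opens the strained cyclopropene to a zinc 2-methylprop-1-enyl carbene, which cyclopropanates the terminal C=CH2 of the 2-ethoxydiene, the most electron-rich and least hindered alkene, and so forms the C6–C7 bond in the 1-ethoxy-1,2-dialkenylcyclopropane 14. The cis isomer then undergoes a [3,3] shift through a boat transition state that breaks the oxygen-substituted ring bond and joins the CMe2 terminus to the cyclopentene CH (C4–C3a), the closest known reaction type being the tandem metal-vinylcarbene cyclopropanation and cis-divinylcyclopropane rearrangement used as a formal (4+3) cycloaddition. The seven-membered ring is therefore closed by sigmatropic ring expansion of the three-membered ring and not by an end-to-end cyclisation, and the tetrasubstituted enol ether that results marks C8 as the later ketone. The one new stereocentre, C3a, is controlled by the quaternary carbon C1, because the cyclopropane can sit only over the cyclopentene face that carries the methyl group while the dioxolane blocks the other. The step needs selectivity for the enol ether double bond, a cis arrangement of the two alkenyl groups and this facial preference; the first follows from the electrophilic carbene, and the other two are secured because the doubly allylic, oxygen-substituted ring bond should open reversibly at the temperature that the inward methyl group of the CMe2 terminus demands, so that the trans isomer and the wrong-face cis isomer feed the one unhindered boat.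

Step 10
Reactants: 15 2-[(1R,3aS)-8-ethoxy-1,4,4-trimethyl-1,2,3,3a,4,7-hexahydroazulen-1-yl]-1,3-dioxolane
Product: 16 2-[(1R,3aS)-8-ethoxy-1,4,4-trimethyl-1,2,3,3a,4,5,6,7-octahydroazulen-1-yl]-1,3-dioxolane
Conditions: H2 (1 atm), 5% Pd/C, EtOAc, Et3N (1 vol%), room temperature
Reagents that add atoms: none
Why: Heterogeneous catalytic hydrogenation should saturate only the cis-disubstituted C5=C6 alkene, since the tetrasubstituted enol ether is too hindered and the amine suppresses acid-induced cleavage of enol ether and acetal.

Step 11
Reactants: 16 2-[(1R,3aS)-8-ethoxy-1,4,4-trimethyl-1,2,3,3a,4,5,6,7-octahydroazulen-1-yl]-1,3-dioxolane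
Product: 18 cis-fused ketone (3R,3aR,8aR)-3-(1,3-dioxolan-2-yl)-3,8,8-trimethyloctahydroazulen-4(1H)-one, via trans-fused ketone 17 (not isolated)
Conditions: 0.5 M aqueous HCl, THF, 0 °C; then NaOMe (0.2 equiv), MeOH, room temperature
Reagents that add atoms: water O
Why: Enol ether hydrolysis (C-protonation, then collapse of the hemiacetal) leaves the hindered dioxolane intact, and enolate equilibration should convert any trans-fused epimer 17 into the cis-fused ketone, in which the carbonyl-bearing ring bond at C8a lies beside the C1 methyl group and not beside the larger dioxolane, so C8a is set under thermodynamic control.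

Step 12
Reactants: 18 cis-fused ketone
Product: 19 2-[(1R,3aR,8aS)-1,4,4-trimethyl-8-methylidenedecahydroazulen-1-yl]-1,3-dioxolane
Conditions: Ph3PCH3Br (3 equiv), KOtBu (2.8 equiv), toluene, room temperature → 70 °C
Reagents that add atoms: methyltriphenylphosphonium bromide C[P+](c1ccccc1)(c1ccccc1)c1ccccc1.[Br-]
Why: Wittig methylenation with the salt-free ylide converts the hindered ketone into the exocyclic alkene and thereby locks the ring fusion, the α-centre being already at its equilibrium configuration.

Step 13
Reactants: 19 2-[(1R,3aR,8aS)-1,4,4-trimethyl-8-methylidenedecahydroazulen-1-yl]-1,3-dioxolane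
Product: 20 (1R,3aR,8aS)-1,4,4-trimethyl-8-methylidenedecahydroazulene-1-carbaldehyde
Conditions: 1 M aqueous HCl, THF, 40 °C
Reagents that add atoms: water O
Why: Acetal hydrolysis in dilute aqueous acid, which is too weak to protonate the isolated 1,1-disubstituted alkene, frees an aldehyde that has no α-hydrogen.

Step 14
Reactants: 20 (1R,3aR,8aS)-1,4,4-trimethyl-8-methylidenedecahydroazulene-1-carbaldehyde
Product: 21 (1R,3aR,8aS)-1-(2-methoxyvinyl)-1,4,4-trimethyl-8-methylidenedecahydroazulene (E/Z mixture)
Conditions: MeOCH2PPh3Cl (2 equiv), KOtBu (1.9 equiv), THF, 0 °C → room temperature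
Reagents that add atoms: (methoxymethyl)triphenylphosphonium chloride COC[P+](c1ccccc1)(c1ccccc1)c1ccccc1.[Cl-]
Why: Wittig homologation adds the acetal carbon C1′ as an enol ether, and the alkene geometry is irrelevant because both alkene carbons become sp3 in step 16.

Step 15
Reactants: 22 methyl (R)-2-hydroxybut-3-enoate; 23 tert-butyl acrylate
Product: 24 1-tert-butyl 5-methyl (2E,4R)-4-hydroxypent-2-enedioate
Conditions: second-generation Grubbs catalyst (5 mol%), 23 (3 equiv), CH2Cl2, 40 °C
Reagents that add atoms: none
Why: Olefin cross-metathesis of a terminal allylic alkene with an electron-poor acrylate favours the (E)-cross product, adds the later lactone carbonyl C3′ as an acid-labile ester and does not involve the carbinol stereocentre.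

Step 16
Reactants: 21 (1R,3aR,8aS)-1-(2-methoxyvinyl)-1,4,4-trimethyl-8-methylidenedecahydroazulene; 24 1-tert-butyl 5-methyl (2E,4R)-4-hydroxypent-2-enedioate
Product: 25 mixed bromoacetal Az–CHBr–CH(OMe)–O–CH(CO2Me)–CH=CH–CO2tBu
Conditions: NBS (1.1 equiv), 24 (3 equiv), CH2Cl2, −78 → −20 °C
Reagents that add atoms: N-bromosuccinimide O=C1CCC(=O)N1Br
Why: Bromoacetalisation, in which Br+ adds to the nucleophilic β-carbon of the enol ether (far more reactive than the isolated alkene) and the alcohol captures the oxocarbenium ion; the two new centres are transient.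

Step 17
Reactants: 25 mixed bromoacetal
Product: 26 methyl (2R,3R)-3-(2-tert-butoxy-2-oxoethyl)-5-methoxy-4-Az-tetrahydrofuran-2-carboxylate (mixture at C4 and C5)
Conditions: Bu3SnH (1.3 equiv, slow addition), AIBN (0.1 equiv), benzene, 80 °C
Reagents that add atoms: none
Why: Ueno–Stork reaction, a 5-exo-trig closure of the acetal-flanked radical onto the β-carbon of the enoate through a chair-like transition state with the methyl ester pseudo-equatorial, forms the C8′–C5′ bond and should set C5′ trans to the ester at C6′; the configuration at C8′ is erased in step 18.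

Step 18
Reactants: 26 tetrahydrofuran methyl acetal
Product: 27 methyl (2R,3R)-3-(2-tert-butoxy-2-oxoethyl)-4-Az-2,3-dihydrofuran-2-carboxylate
Conditions: Me3SiOTf (1.3 equiv), iPr2NEt (1.6 equiv), CH2Cl2, −40 → 0 °C
Reagents that add atoms: none
Why: Acetal-to-enol-ether elimination, in which silylation of the exocyclic methoxy group gives the cyclic oxocarbenium ion and the amine removes its only β-proton, turns C1′ and C8′ into a ring enol ether whatever their configuration was.

Step 19
Reactants: 27 dihydrofuran
Product: 28 bromo methyl acetal (Br at C8′ trans to the C5′ side chain; OMe at C1′ trans to Br)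
Conditions: NBS (1.05 equiv), MeOH–CH2Cl2 (1:4), −78 °C
Reagents that add atoms: N-bromosuccinimide O=C1CCC(=O)N1Br; methanol CO
Why: Bromoetherification of the ring enol ether, with Br+ approaching C8′ anti to the neighbouring CH2CO2tBu group and methanol opening the bromonium ion trans to bromine, should place the methoxy group on the same face as that side chain.

Step 20
Reactants: 28 bromo methyl acetal
Product: 29 all-cis methyl acetal (OMe, Az and CH2CO2tBu on one face; CO2Me on the other)
Conditions: Bu3SnH (1.5 equiv), Et3B (0.2 equiv), air, toluene, −78 → −40 °C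
Reagents that add atoms: none
Why: Radical debromination, in which the planar tertiary radical at C8′ is flanked on one face by both the methoxy group and the side chain, so tin hydride should deliver hydrogen to the open face and fix the hydroazulenyl group cis to both, the contra-steric C8′ configuration that the target needs (hydrogen-atom transfer anti to vicinal substituents of a cyclic radical).

Step 21
Reactants: 29 all-cis methyl acetal
Product: 31 methyl (1S,5R,6R,8R)-3-oxo-8-Az-2,7-dioxabicyclo[3.2.1]octane-6-carboxylate, via carboxylic acid 30 (not isolated)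
Conditions: CF3CO2H–CH2Cl2 (1:5), 0 °C, 1 h
Reagents that add atoms: none
Why: Acid-mediated ester cleavage and transacetalising lactonisation, in which the side-chain carboxyl group captures the oxocarbenium ion at C1′ to close the six-membered lactone by 6-exo attack, which is possible only from the face of the side chain, so C1′ is set by the bridge and the brief cold exposure should spare the exocyclic alkene.

Step 22
Reactants: 31 bicyclic lactone
Product: 32 C4′ alcohol of 31 (OH on the face of the O7′–C6′ bridge)
Conditions: KN(SiMe3)2 (1.1 equiv), THF, −78 °C; 2-(phenylsulfonyl)-3-phenyloxaziridine, −78 °C; NH4Cl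
Reagents that add atoms: 2-(phenylsulfonyl)-3-phenyloxaziridine O=S(=O)(N1OC1c1ccccc1)c1ccccc1
Why: Davis hydroxylation of the lactone enolate (the lactone CH2 being the most acidic site), with the oxidant approaching C4′ from the face of the two-atom bridge because the hydroazulenyl group on C8′ covers the other, should give the equatorial alcohol, which is also the more stable epimer.

Step 23
Reactants: 32 C4′ alcohol
Product: 33 target, methyl (1S,4S,5R,6R,8R)-4-acetoxy-3-oxo-8-Az-2,7-dioxabicyclo[3.2.1]octane-6-carboxylate
Conditions: Ac2O, DMAP (0.1 equiv), pyridine, CH2Cl2, 0 °C → room temperature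
Reagents that add atoms: acetic anhydride CC(=O)OC(C)=O
Why: DMAP-catalysed acylation of the secondary alcohol, which touches no stereocentre.

Compound list

1 | tert-butyl 2-oxocyclopentane-1-carboxylate | CC(C)(C)OC(=O)C1CCCC1=O | starting material
2 | tert-butyl (R)-1-methyl-2-oxocyclopentane-1-carboxylate | CC(C)(C)OC(=O)[C@]1(C)CCCC1=O | intermediate
3 | tert-butyl (R)-1-methyl-2-(trifluoromethylsulfonyloxy)cyclopent-2-ene-1-carboxylate | CC(C)(C)OC(=O)[C@]1(C)CCC=C1OS(=O)(=O)C(F)(F)F | intermediate
4 | [(S)-1-methyl-2-(trifluoromethylsulfonyloxy)cyclopent-2-en-1-yl]methanol | OC[C@]1(C)CCC=C1OS(=O)(=O)C(F)(F)F | intermediate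
5 | (R)-1-methyl-2-(trifluoromethylsulfonyloxy)cyclopent-2-ene-1-carbaldehyde | O=C[C@]1(C)CCC=C1OS(=O)(=O)C(F)(F)F | intermediate
6 | (R)-5-(1,3-dioxolan-2-yl)-5-methylcyclopent-1-en-1-yl trifluoromethanesulfonate | FC(F)(F)S(=O)(=O)OC1=CCC[C@@]1(C)C2OCCO2 | intermediate
7 | tributyl(1-ethoxyvinyl)stannane | CCCC[Sn](CCCC)(CCCC)C(=C)OCC | starting material
8 | 2-[(R)-2-(1-ethoxyvinyl)-1-methylcyclopent-2-en-1-yl]-1,3-dioxolane (key-step precursor) | C=C(OCC)C1=CCC[C@@]1(C)C2OCCO2 | intermediate
9 | 3-methylbut-2-enal | CC(C)=CC=O | starting material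
10 | 3-methylbut-2-enal tosylhydrazone | CC(C)=CC=NNS(=O)(=O)c1ccc(C)cc1 | intermediate
11 | sodium salt of 10 | CC(C)=CC=N[N-]S(=O)(=O)c1ccc(C)cc1.[Na+] | intermediate
12 | 1-diazo-3-methylbut-2-ene | CC(C)=CC=[N+]=[N-] | intermediate
13 | 3,3-dimethylcyclopropene | CC1(C)C=C1 | intermediate
14 | 2-{(R)-2-[(1R,2S)-1-ethoxy-2-(2-methylprop-1-en-1-yl)cyclopropyl]-1-methylcyclopent-2-en-1-yl}-1,3-dioxolane (cis-dialkenylcyclopropane) | CCO[C@@]1(C[C@H]1C=C(C)C)C2=CCC[C@@]2(C)C3OCCO3 | intermediate
15 | 2-[(1R,3aS)-8-ethoxy-1,4,4-trimethyl-1,2,3,3a,4,7-hexahydroazulen-1-yl]-1,3-dioxolane (key-step product) | CCOC1=C2[C@@H](CC[C@@]2(C)C3OCCO3)C(C)(C)C=CC1 | intermediate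
16 | 2-[(1R,3aS)-8-ethoxy-1,4,4-trimethyl-1,2,3,3a,4,5,6,7-octahydroazulen-1-yl]-1,3-dioxolane | CCOC1=C2[C@@H](CC[C@@]2(C)C3OCCO3)C(C)(C)CCC1 | intermediate
17 | trans-fused ketone, the C3a epimer of 18 (ketone numbering) | O=C1CCCC(C)(C)[C@@H]2CC[C@@](C)(C3OCCO3)[C@@H]12 | intermediate
18 | (3R,3aR,8aR)-3-(1,3-dioxolan-2-yl)-3,8,8-trimethyloctahydroazulen-4(1H)-one (cis-fused) | O=C1CCCC(C)(C)[C@@H]2CC[C@@](C)(C3OCCO3)[C@H]12 | intermediate
19 | 2-[(1R,3aR,8aS)-1,4,4-trimethyl-8-methylidenedecahydroazulen-1-yl]-1,3-dioxolane | C=C1CCCC(C)(C)[C@@H]2CC[C@@](C)(C3OCCO3)[C@H]12 | intermediate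
20 | (1R,3aR,8aS)-1,4,4-trimethyl-8-methylidenedecahydroazulene-1-carbaldehyde | C=C1CCCC(C)(C)[C@@H]2CC[C@@](C)(C=O)[C@H]12 | intermediate
21 | (1R,3aR,8aS)-1-(2-methoxyvinyl)-1,4,4-trimethyl-8-methylidenedecahydroazulene, E/Z mixture | C=C1CCCC(C)(C)[C@@H]2CC[C@@](C)(C=COC)[C@H]12 | intermediate
22 | methyl (R)-2-hydroxybut-3-enoate | C=C[C@@H](O)C(=O)OC | starting material
23 | tert-butyl acrylate | C=CC(=O)OC(C)(C)C | starting material
24 | 1-tert-butyl 5-methyl (2E,4R)-4-hydroxypent-2-enedioate | CC(C)(C)OC(=O)/C=C/[C@@H](O)C(=O)OC | intermediate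
25 | mixed bromoacetal of 21 with 24, mixture at CHBr and at the acetal carbon | C=C1CCCC(C)(C)[C@@H]2CC[C@@](C)(C(Br)C(OC)O[C@@H](C(=O)OC)/C=C/C(=O)OC(C)(C)C)[C@H]12 | intermediate
26 | methyl (2R,3R)-3-(2-tert-butoxy-2-oxoethyl)-5-methoxy-4-Az-tetrahydrofuran-2-carboxylate, mixture at C4 and C5 | C=C1CCCC(C)(C)[C@@H]2CC[C@@](C)(C3C(OC)O[C@@H](C(=O)OC)[C@@H]3CC(=O)OC(C)(C)C)[C@H]12 | intermediate
27 | methyl (2R,3R)-3-(2-tert-butoxy-2-oxoethyl)-4-Az-2,3-dihydrofuran-2-carboxylate | C=C1CCCC(C)(C)[C@@H]2CC[C@@](C)(C3=CO[C@@H](C(=O)OC)[C@@H]3CC(=O)OC(C)(C)C)[C@H]12 | intermediate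
28 | 4-bromo-5-methoxy derivative of 27: Br trans to the C3 side chain, OMe trans to Br | C=C1CCCC(C)(C)[C@@H]2CC[C@@](C)([C@]3(Br)[C@H](OC)O[C@@H](C(=O)OC)[C@@H]3CC(=O)OC(C)(C)C)[C@H]12 | intermediate
29 | all-cis methyl acetal: OMe, Az and CH2CO2tBu on one face, CO2Me on the other | C=C1CCCC(C)(C)[C@@H]2CC[C@@](C)([C@@H]3[C@H](OC)O[C@@H](C(=O)OC)[C@@H]3CC(=O)OC(C)(C)C)[C@H]12 | intermediate
30 | carboxylic acid from 29 (tert-butyl ester cleaved) | C=C1CCCC(C)(C)[C@@H]2CC[C@@](C)([C@@H]3[C@H](OC)O[C@@H](C(=O)OC)[C@@H]3CC(=O)O)[C@H]12 | intermediate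
31 | methyl (1S,5R,6R,8R)-3-oxo-8-Az-2,7-dioxabicyclo[3.2.1]octane-6-carboxylate | C=C1CCCC(C)(C)[C@@H]2CC[C@@](C)([C@@H]3[C@@H]4OC(=O)C[C@H]3[C@H](C(=O)OC)O4)[C@H]12 | intermediate
32 | 4-hydroxy derivative of 31, OH on the face of the O7–C6 bridge | C=C1CCCC(C)(C)[C@@H]2CC[C@@](C)([C@@H]3[C@@H]4OC(=O)[C@@H](O)[C@H]3[C@H](C(=O)OC)O4)[C@H]12 | intermediate
33 | methyl (1S,4S,5R,6R,8R)-4-acetoxy-3-oxo-8-[(1R,3aR,8aS)-1,4,4-trimethyl-8-methylidenedecahydroazulen-1-yl]-2,7-dioxabicyclo[3.2.1]octane-6-carboxylate | C=C1CCCC(C)(C)[C@@H]2CC[C@@](C)([C@@H]3[C@@H]4OC(=O)[C@@H](OC(C)=O)[C@H]3[C@H](C(=O)OC)O4)[C@H]12 | target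

Total step count: 23. Longest linear sequence: 20 steps (steps 1–6, 9–14 and 16–23); steps 7–8 and step 15 are side branches.

Steps most likely to fail

Step 9. The Lewis acid may oligomerise or hydrolyse the acid-labile 2-ethoxydiene faster than it opens the cyclopropene, or the volatile cyclopropene may escape before it reacts. The fallback sets out from diene 8 and tosylhydrazone 10 and comes back at 15. The sodium salt 11 is warmed (dioxane, 40 °C, benzyltriethylammonium chloride) with Rh2(OAc)4 and 8, so that the diazoalkene 12 is decomposed by the rhodium catalyst as it forms and the same alkenylcarbene is transferred to the enol ether under neutral conditions. This gives the cyclopropane 14, which is heated in toluene to 15 as before. This fallback makes no compound outside the numbered list (F0).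

Step 20. Hydrogen may be delivered to the wrong face of the crowded tertiary radical, or the tertiary bromide may lose HBr before it is reduced, which would give the C8′ epimer or return 27. The fallback sets out from 27 and comes back at 31. Me3SiOTf and 2,6-lutidine (CH2Cl2, 0 °C, then water) cleave only the tert-butyl ester and give the dihydrofuran acid F1. N-Iodosuccinimide (NaHCO3, CH2Cl2, −40 °C) then effects iodolactonisation, iodine adding to C8′ anti to the side chain and the carboxylate closing on C1′ from its own face, to give the bicyclic iodolactone F2. Bu3SnH with Et3B and air removes the iodine; the bridge radical should be reduced with the hydroazulenyl group settling over the lactone, away from the exo ester, to give 31. Ring closure here precedes C–H bond formation, so C8′ is decided in the rigid bicycle and not in the monocycle.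

Step 12. The basic ylide may enolise the hindered ketone instead of adding to it, so that conversion stalls and the ring-fusion centre next to the carbonyl group drifts during prolonged heating. The fallback sets out from 18 and comes back at 19 by a Peterson olefination in two stages. Me3SiCH2Li premixed with anhydrous CeCl3 (THF, −78 °C) adds to the carbonyl group without deprotonation and gives the β-hydroxysilane F3. KH (THF, 0 °C → room temperature) then eliminates the silanolate and returns the alkene 19.

Further compounds

F0 | step 9 | none | none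
F1 | step 20 | dihydrofuran acid (27 with CO2H in place of CO2tBu) | C=C1CCCC(C)(C)[C@@H]2CC[C@@](C)(C3=CO[C@@H](C(=O)OC)[C@@H]3CC(=O)O)[C@H]12
F2 | step 20 | 8-iodo derivative of 31 (iodine on the one-atom bridge, syn to the O7–C6 bridge) | C=C1CCCC(C)(C)[C@@H]2CC[C@@](C)([C@]3(I)[C@@H]4OC(=O)C[C@H]3[C@H](C(=O)OC)O4)[C@H]12
F3 | step 12 | β-hydroxysilane from 18 (tertiary alcohol with CH2SiMe3, mixture at the carbinol carbon) | C[Si](C)(C)CC1(O)CCCC(C)(C)[C@@H]2CC[C@@](C)(C3OCCO3)[C@H]12
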